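How high does the target stand in this flask within 6.0 min, and when?

all flasks: free catalyst 0.55 µM
- Saturday's: starting material 1 mM; second substrate 1 mM; reagent 0.90 mM; the very flask that is asked about, followed so far
- Tuesday's: starting material 2 mM; second substrate 1 mM; reagent 0.90 mM; run made earlier
- flask: starting material 1.0 mM; second substrate 1.00 mM; reagent 0.900 mM; time 6.0 min

Saturday's run (percent of the starting material charged)

| time / s | target / % |
|---|---|
| 10.0 | 22.9 |
| 20.0 | 34.9 |
| 40.0 | 39.3 |
| 80.0 | 36.3 |

Tuesday's run (percent of the starting material charged)

| time / min | target / % |
|---|---|
| 0.167 | 19.3 |
| 0.417 | 27.3 |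
| 1.00 | 26.9 |
| 2.50 | 25.1 |

(readings scatter by 0.5 percentage points)

1. time up to 6.0 min at which target stands highest
2. the amount of target, in percent of the starting material charged, at that time

For you at the bench: in this flask the starting material and the second substrate compete through one catalyst for the reagent, the limiting reagent, charged at less than the two together. A statistical split shares the reagent as the charges stand, and that is your zero. Tuesday's highest reading has 60.7% of the reagent in target, against a statistical 66.7%. Counting the rest of the reagent as second product, though some of it may still be unused, you read 0.771: the selectivity factor, target per second product at the top divided by the charge ratio of starting material to second substrate. It stands below the statistical 1.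

This flask has a charge ratio of 1.00, so I reckon 43.5% of its reagent goes to target, which is 39.2% of the starting material. Saturday's readings on this flask top at 39.3%, so expect the top near 0.67 min. Don't leave it standing: by 1.3 min Saturday's reading was down to 36.3%.

The forecast gives 39.8% at 0.62 min, holding that “target leaks back through the reversible step”. The flask gives 39.1% at 0.718 min.

    starting material + free catalyst ⇌ catalyst intermediate A (K = 1000 L mol⁻¹, k = 3.90 × 10⁵ L mol⁻¹ s⁻¹)
    reagent + catalyst intermediate A ⇌ free catalyst + target (K = 12.0, k = 4.70 × 10⁵ L mol⁻¹ s⁻¹)
    second substrate + free catalyst ⇌ catalyst intermediate B (K = 1900 L mol⁻¹, k = 8.60 × 10⁶ L mol⁻¹ s⁻¹)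
    reagent + catalyst intermediate B → free catalyst + second product (k = 1.70 × 10⁵ L mol⁻¹ s⁻¹)
    2 free catalyst ⇌ resting dimer, settled at all times (K = 7.70 × 10⁵ L mol⁻¹)

Now take the neighbouring flask, with 1.7 mM of starting material and its other charges as here. Its charge ratio is 1.70, so with the same factor I reckon 56.7% of the reagent in target at the top, which is 30.0% of that flask's starting material. The simulation of that flask tops at 30.4%. At 6.00 min its target stands at 20.3%.

The readings stem from a simulated flask for substances that don't exist; the scatter is artificial.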